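The target is cut back first at the ring B benzylic alcohol (to an aldehyde) and the ring A C6 phenol (to a MOM ether). The C2–O(aryl) and C1–C(=O) bonds of ring A are then cut together, giving the C1≡C2 aryne of ring A and a ring B aryl methyl carbonate.
The feature that allows this: in ring A the ester carbon C1 lies between the aryloxy carbon C2 and the oxygenated carbon C6, the pattern a 3-alkoxyaryne (triple bond C1–C2, alkoxy on C6) imposes on a nucleophile (to C2) and an electrophile (to C1).
Ring A forward: 2-bromo-3-methylphenol → MOM ether → meta C–H borylation/oxidation (second oxygen, differentiated from the first) → prenylation at the brominated carbon → carbamate-directed silylation at C1 → ortho-silylaryl triflate 14 (six steps).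
Ring B forward: 2,4-dimethoxybenzaldehyde → Dakin oxidation → ortho-formylation → methyl carbonate → dimethyl acetal 21 (four steps).
The rings are joined in step 11 through the ether oxygen while the ester is installed on C1; no ring is formed. Acid then frees the aldehyde and the C6 phenol, and NaBH4 gives the benzylic alcohol.
Stereochemistry: the target has no stereocentre and no stereogenic double bond, so nothing has to be controlled.

Key step: step 11

Remark on the chemistry: ring A is numbered C1 (ester carbon), C2 (aryloxy), C3 (H), C4 (methyl), C5 (prenyl), C6 (hydroxyl); ring B is numbered C1' (ether oxygen), C2' (CH2OH), C4' and C6' (methoxy). Systematic names in the compound list use their own locants.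

Step 1
Reactants: 1 2-bromo-3-methylphenol
Product: 2 MOM ether [2-bromo-1-(methoxymethoxy)-3-methylbenzene]
Conditions: MOMCl, iPr2NEt, CH2Cl2, 0 °C → rt
Reagents that add atoms: chloromethyl methyl ether, COCCl
Why: Standard methoxymethyl protection of a phenol (Williamson-type O-alkylation with MOMCl and an amine base) should proceed cleanly, and the MOM ether is chosen because it later serves as ortho-directing group and as the C6 alkoxy substituent that steers the aryne addition.

Step 2
Reactants: 2 MOM ether
Product: 4 para-bromophenol [4-bromo-3-(methoxymethoxy)-5-methylphenol], via aryl pinacol boronate 3 (not isolated)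
Conditions: [Ir(OMe)(cod)]2 (1.5 mol%), dtbpy (3 mol%), B2pin2, THF, 80 °C; then NaOH, aq. H2O2, THF, 0 °C → rt
Reagents that add atoms: hydrogen peroxide, OO (phenolic oxygen); bis(pinacolato)diboron, CC1(C)OB(OC1(C)C)B1OC(C)(C)C(C)(C)O1 (boryl group of intermediate 3 only)
Why: Iridium-catalysed aromatic C–H borylation is sterically controlled, so the 1,2,3-trisubstituted arene 2 should be borylated only at the single position lacking an ortho neighbour (meta to OMOM and to CH3, para to Br) with the C–Br bond untouched, and basic H2O2 oxidation of the boronate in the same flask (one-pot C–H borylation/oxidation) places the second ring A oxygen already differentiated from the first.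

Step 3
Reactants: 4 para-bromophenol; 5 prenyl bromide
Product: 7 prenyl phenol [3-(methoxymethoxy)-5-methyl-4-(3-methylbut-2-en-1-yl)phenol], via dilithio phenoxide 6 (not isolated)
Conditions: t-BuLi (3.1 equiv), THF, −78 °C; CuBr·SMe2 (20 mol%), then 5, −78 → 0 °C; aq. NH4Cl
Reagents that add atoms: none
Why: After deprotonation of the phenol, bromine–lithium exchange with t-BuLi gives the dilithio species 6, whose aryl carbon (chelated by the ortho MOM ether) is far more nucleophilic than the lithium phenoxide oxygen at low temperature and, under copper catalysis, is allylated by prenyl bromide at its primary carbon (copper-mediated SN2 allylation of an aryl organometallic), so the prenyl group should enter exactly where bromine stood.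

Step 4
Reactants: 7 prenyl phenol
Product: 8 aryl carbamate [3-(methoxymethoxy)-5-methyl-4-(3-methylbut-2-en-1-yl)phenyl N-(propan-2-yl)carbamate]
Conditions: iPrNCO, Et3N (cat.), CH2Cl2, rt
Reagents that add atoms: isopropyl isocyanate, CC(C)N=C=O
Why: Amine-catalysed addition of the phenol to the isocyanate (carbamoylation) should give the N-isopropyl carbamate, which is a strong ortho-directing group and can later be removed under mild, non-hydrolytic conditions.

Step 5
Reactants: 8 aryl carbamate
Product: 12 ortho-silyl carbamate [3-(methoxymethoxy)-5-methyl-4-(3-methylbut-2-en-1-yl)-2-(trimethylsilyl)phenyl N-(propan-2-yl)carbamate], via N-silyl carbamate 9 (not isolated), via C1 aryllithium 10 (not isolated), via N-silyl C-silyl carbamate 11 (not isolated)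
Conditions: TBSOTf (1.05 equiv), TMEDA, Et2O, 0 °C → rt; n-BuLi, TMEDA, −78 °C; TMSCl, −78 °C → rt; cold aq. NaHSO4 work-up
Reagents that add atoms: chlorotrimethylsilane, C[Si](C)(C)Cl; tert-butyldimethylsilyl triflate, CC(C)(C)[Si](C)(C)OS(=O)(=O)C(F)(F)F (N-silyl group of intermediates 9 to 11 only)
Why: This is a directed ortho-metalation in which the carbamate N–H is first masked in situ by silylation (it should take up TBSOTf faster than the amine-buffered reagent can activate the MOM acetal), n-BuLi/TMEDA then removes the C1 proton, which is flanked and acidified by both the carbamate and the MOM ether and should be lost faster than H-3 or the allylic–benzylic CH2, TMSCl silylates the aryllithium, and the N-silyl group falls off on aqueous work-up.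

Step 6
Reactants: 12 ortho-silyl carbamate
Product: 14 ring A silyl triflate [3-(methoxymethoxy)-5-methyl-4-(3-methylbut-2-en-1-yl)-2-(trimethylsilyl)phenyl trifluoromethanesulfonate], via ortho-silyl phenol 13 (not isolated)
Conditions: Et2NH, DBU, MeCN, 40 °C; then PhNTf2, rt
Reagents that add atoms: N-phenylbis(trifluoromethanesulfonimide), O=S(=O)(N(c1ccccc1)S(=O)(=O)C(F)(F)F)C(F)(F)F
Why: DBU deprotonates the carbamate N–H so that the aryloxide is expelled (E1cB cleavage) while diethylamine traps the isopropyl isocyanate as a urea, and the hindered ortho-silyl phenoxide is then sulfonylated in the same flask by the mild triflating agent PhNTf2, the established carbamate route to ortho-silylaryl triflates that avoids protodesilylation.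

Step 7
Reactants: 15 2,4-dimethoxybenzaldehyde
Product: 17 2,4-dimethoxyphenol, via aryl formate 16 (not isolated)
Conditions: mCPBA, CH2Cl2, 0 °C → rt; then KOH, MeOH/H2O, 0 °C; acidify
Reagents that add atoms: 3-chloroperoxybenzoic acid, OOC(=O)c1cccc(Cl)c1
Why: Dakin-type Baeyer–Villiger oxidation: in the peracid adduct of this electron-rich aldehyde the aryl group migrates in preference to hydride, giving the aryl formate 16, which is saponified in the same flask to the phenol.

Step 8
Reactants: 17 2,4-dimethoxyphenol
Product: 18 salicylaldehyde [2-hydroxy-3,5-dimethoxybenzaldehyde]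
Conditions: MgCl2, Et3N, (CH2O)n, MeCN, reflux; aq. HCl work-up
Reagents that add atoms: paraformaldehyde (as formaldehyde), C=O
Why: Magnesium-mediated ortho-formylation (Casnati–Skattebøl reaction): the magnesium phenoxide delivers formaldehyde to the only unsubstituted ortho carbon and a second equivalent of formaldehyde oxidises the resulting benzylic alkoxide to the aldehyde by hydride transfer, so a single regioisomer should form.

Step 9
Reactants: 18 salicylaldehyde; 19 methyl chloroformate
Product: 20 formyl aryl carbonate [2-formyl-4,6-dimethoxyphenyl methyl carbonate]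
Conditions: Et3N, CH2Cl2, 0 °C
Reagents that add atoms: none
Why: O-Acylation of the phenol with the chloroformate under amine base (carbonate formation) should be straightforward since the phenolic oxygen is the only nucleophilic site, and it installs the acyl donor that the aryl anion will later collect.

Step 10
Reactants: 20 formyl aryl carbonate
Product: 21 ring B acetal carbonate [2-(dimethoxymethyl)-4,6-dimethoxyphenyl methyl carbonate]
Conditions: HC(OMe)3, p-TsOH·H2O (cat.), CH2Cl2, rt; Et3N quench
Reagents that add atoms: trimethyl orthoformate, COC(OC)OC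
Why: Acid-catalysed acetalisation with trimethyl orthoformate as methanol source and water scavenger should convert the aldehyde, made more electrophilic by the ortho carbonate, into the dimethyl acetal while the aryl carbonate, which needs base for transesterification, survives; the acetal is required because a free ortho-formyl group would capture the aryl anion of the next step intramolecularly.

Step 11
Reactants: 14 ring A silyl triflate; 21 ring B acetal carbonate
Product: 25 protected diaryl ether ester [methyl 6-[2-(dimethoxymethyl)-4,6-dimethoxyphenoxy]-2-(methoxymethoxy)-4-methyl-3-(3-methylbut-2-en-1-yl)benzoate], via ring A aryne 22 (not isolated), via potassium aryloxide 23 (not isolated), via aryl potassium species 24 (not isolated)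
Conditions: KF (3 equiv), 18-crown-6 (3 equiv), 21 (2 equiv), 4 Å MS, THF (0.3 M), 0 °C → rt
Reagents that add atoms: none
Why: Proposed new method: fluoride removes the trimethylsilyl group of 14 with loss of triflate to give aryne 22 (C1≡C2), while a little fluoride attack at the carbonate carbonyl of 21 liberates aryloxide 23 as chain initiator; 23 adds to C2 of the aryne, and the resulting C1 aryl anion 24 attacks the carbonate carbonyl of a further molecule of 21, whose tetrahedral intermediate expels the aryloxide (a better leaving group than methoxide), leaving the methyl ester on C1 and returning 23 to the chain, in sum a formal insertion of the aryne into the ArO–C(=O) bond. The closest known reactions are fluoride-triggered aryne insertions into acyl–nitrogen, acyl–carbon and acyl–chlorine bonds, three-component couplings of arynes with a nucleophile and CO2, and the O-arylation of phenoxides by arynes; new here is an aryl carbonate acting as O-nucleophile and acyl donor at once. No ring is closed and no stereocentre is formed. The step needs regioselectivity (aryloxide to C2, acyl to C1), which the C6 methoxymethoxy group should secure by distorting the aryne so that the nucleophile attacks the distal carbon C2 and the charge develops at C1 next to the inductively withdrawing oxygen. It also needs O- over C-arylation, secured because both ortho positions and the para position of 23 are substituted, and acyl capture ahead of protonation, for which the non-acidic solvent, dry conditions, excess 21 and high concentration are chosen.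

Step 12
Reactants: 25 protected diaryl ether ester
Product: 26 aldehyde phenol [methyl 6-(2-formyl-4,6-dimethoxyphenoxy)-2-hydroxy-4-methyl-3-(3-methylbut-2-en-1-yl)benzoate]
Conditions: 2 M aq. HCl, THF/MeOH, 40 °C
Reagents that add atoms: water, O
Why: Aqueous acid hydrolyses both acetals in one operation (acetal hydrolysis), the phenolic MOM ether being labilised by the neighbouring ester carbonyl, while the methyl ester, the diaryl ether and the aryl methyl ethers are inert and the trisubstituted prenyl alkene should not be protonated at a competitive rate in dilute acid at 40 °C.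

Step 13
Reactants: 26 aldehyde phenol
Product: 27 target CNP0583011.0 [methyl 2-hydroxy-6-[2-(hydroxymethyl)-4,6-dimethoxyphenoxy]-4-methyl-3-(3-methylbut-2-en-1-yl)benzoate]
Conditions: NaBH4, MeOH/THF, 0 °C; aq. NH4Cl
Reagents that add atoms: none
Why: Borohydride reduction is chemoselective for the aldehyde, because the methyl ester is di-ortho-substituted and hydrogen-bonded to the C6 hydroxyl and is not reduced by NaBH4 at 0 °C, and a short reaction time with a buffered quench keeps the new benzylic alkoxide from closing the eight-membered lactone onto that ester.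

Compound list
1 | 2-bromo-3-methylphenol | Cc1cccc(O)c1Br | starting material
2 | 2-bromo-1-(methoxymethoxy)-3-methylbenzene | COCOc1cccc(C)c1Br | intermediate
3 | 2-[4-bromo-3-(methoxymethoxy)-5-methylphenyl]-4,4,5,5-tetramethyl-1,3,2-dioxaborolane (not isolated) | COCOc1cc(B2OC(C)(C)C(C)(C)O2)cc(C)c1Br | intermediate
4 | 4-bromo-3-(methoxymethoxy)-5-methylphenol | COCOc1cc(O)cc(C)c1Br | intermediate
5 | prenyl bromide (1-bromo-3-methylbut-2-ene) | CC(C)=CCBr | starting material
6 | lithium 4-lithio-3-(methoxymethoxy)-5-methylphenoxide (not isolated) | COCOc1cc(O[Li])cc(C)c1[Li] | intermediate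
7 | 3-(methoxymethoxy)-5-methyl-4-(3-methylbut-2-en-1-yl)phenol | COCOc1cc(O)cc(C)c1CC=C(C)C | intermediate
8 | 3-(methoxymethoxy)-5-methyl-4-(3-methylbut-2-en-1-yl)phenyl N-(propan-2-yl)carbamate | CC(C)NC(=O)Oc1cc(C)c(CC=C(C)C)c(OCOC)c1 | intermediate
9 | N-(tert-butyldimethylsilyl) derivative of carbamate 8 (not isolated) | CC(C)N(C(=O)Oc1cc(C)c(CC=C(C)C)c(OCOC)c1)[Si](C)(C)C(C)(C)C | intermediate
10 | C1 (ortho) aryllithium of 9, lithium between the carbamate and the MOM ether (not isolated) | CC(C)N(C(=O)Oc1cc(C)c(CC=C(C)C)c(OCOC)c1[Li])[Si](C)(C)C(C)(C)C | intermediate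
11 | N-(tert-butyldimethylsilyl) C-(trimethylsilyl) carbamate (not isolated) | CC(C)N(C(=O)Oc1cc(C)c(CC=C(C)C)c(OCOC)c1[Si](C)(C)C)[Si](C)(C)C(C)(C)C | intermediate
12 | 3-(methoxymethoxy)-5-methyl-4-(3-methylbut-2-en-1-yl)-2-(trimethylsilyl)phenyl N-(propan-2-yl)carbamate | CC(C)NC(=O)Oc1cc(C)c(CC=C(C)C)c(OCOC)c1[Si](C)(C)C | intermediate
13 | 3-(methoxymethoxy)-5-methyl-4-(3-methylbut-2-en-1-yl)-2-(trimethylsilyl)phenol (not isolated) | COCOc1c(CC=C(C)C)c(C)cc(O)c1[Si](C)(C)C | intermediate
14 | 3-(methoxymethoxy)-5-methyl-4-(3-methylbut-2-en-1-yl)-2-(trimethylsilyl)phenyl trifluoromethanesulfonate | C[Si](C)(C)c1c(OS(=O)(=O)C(F)(F)F)cc(C)c(CC=C(C)C)c1OCOC | intermediate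
15 | 2,4-dimethoxybenzaldehyde | COc1ccc(C=O)c(OC)c1 | starting material
16 | 2,4-dimethoxyphenyl formate (not isolated) | COc1ccc(OC=O)c(OC)c1 | intermediate
17 | 2,4-dimethoxyphenol | COc1ccc(O)c(OC)c1 | intermediate
18 | 2-hydroxy-3,5-dimethoxybenzaldehyde | COc1cc(OC)c(O)c(C=O)c1 | intermediate
19 | methyl chloroformate | COC(=O)Cl | starting material
20 | 2-formyl-4,6-dimethoxyphenyl methyl carbonate | COC(=O)Oc1c(C=O)cc(OC)cc1OC | intermediate
21 | 2-(dimethoxymethyl)-4,6-dimethoxyphenyl methyl carbonate | COC(=O)Oc1c(C(OC)OC)cc(OC)cc1OC | intermediate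
22 | 3-(methoxymethoxy)-5-methyl-4-(3-methylbut-2-en-1-yl)-1,2-didehydrobenzene, the C1≡C2 aryne of ring A (not isolated) | C1#CC=C(C)C(CC=C(C)C)=C1OCOC | intermediate
23 | potassium 2-(dimethoxymethyl)-4,6-dimethoxyphenoxide (not isolated) | [K+].[O-]c1c(C(OC)OC)cc(OC)cc1OC | intermediate
24 | {2-[2-(dimethoxymethyl)-4,6-dimethoxyphenoxy]-6-(methoxymethoxy)-4-methyl-5-(3-methylbut-2-en-1-yl)phenyl}potassium (not isolated) | [K]c1c(Oc2c(C(OC)OC)cc(OC)cc2OC)cc(C)c(CC=C(C)C)c1OCOC | intermediate
25 | methyl 6-[2-(dimethoxymethyl)-4,6-dimethoxyphenoxy]-2-(methoxymethoxy)-4-methyl-3-(3-methylbut-2-en-1-yl)benzoate | COC(=O)c1c(Oc2c(C(OC)OC)cc(OC)cc2OC)cc(C)c(CC=C(C)C)c1OCOC | intermediate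
26 | methyl 6-(2-formyl-4,6-dimethoxyphenoxy)-2-hydroxy-4-methyl-3-(3-methylbut-2-en-1-yl)benzoate | COC(=O)c1c(Oc2c(C=O)cc(OC)cc2OC)cc(C)c(CC=C(C)C)c1O | intermediate
27 | methyl 2-hydroxy-6-[2-(hydroxymethyl)-4,6-dimethoxyphenoxy]-4-methyl-3-(3-methylbut-2-en-1-yl)benzoate (CNP0583011.0) | COC(=O)c1c(Oc2c(CO)cc(OC)cc2OC)cc(C)c(CC=C(C)C)c1O | target

Total step count: 13.
Longest linear sequence: 9 steps (steps 1 to 6, then 11, 12 and 13, from 2-bromo-3-methylphenol).

Steps most likely to fail

Step 11 (proposed new method). The aryl anion may be protonated before it meets a carbonate molecule, by residual water or by hydrogen transfer from the acetal C–H of its own ring B, so that the ether forms without the ester. The chain may also stall if fluoride consumes the carbonate faster than the aryne is released. Fallback with known chemistry, setting out from 14 and 21 and returning at 25: carbonate 21 is methanolysed (K2CO3, MeOH, rt) to 2-(dimethoxymethyl)-4,6-dimethoxyphenol F1. Phenol F1 and triflate 14 are combined with CsF in MeCN at rt, the known O-arylation of phenols by arynes, in which aryne 22 is attacked at C2 and the anion is protonated, to give 2-[3-(methoxymethoxy)-5-methyl-4-(3-methylbut-2-en-1-yl)phenoxy]-1-(dimethoxymethyl)-3,5-dimethoxybenzene F2. Directed ortho-lithiation of F2 (n-BuLi, THF, −78 → −40 °C) at C1 of ring A, the position flanked by the chelating MOM ether and the diaryl ether oxygen, gives the C1-lithiated diaryl ether F3, which is quenched with methyl chloroformate 19 to give 25.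

Step 3. Bromine–lithium exchange on the electron-rich phenoxide may be incomplete, the phenoxide oxygen may be prenylated on warming, or the allylation may partly go through the tertiary terminus of prenyl bromide. Fallback, setting out from 4 and returning at 7: the phenol is silylated (TIPSCl, imidazole, DMF) to [4-bromo-3-(methoxymethoxy)-5-methylphenoxy]tri(propan-2-yl)silane F4. Exchange with t-BuLi (2 equiv, THF, −78 °C) gives the monoanionic aryllithium [2-(methoxymethoxy)-6-methyl-4-(triisopropylsilyloxy)phenyl]lithium F5, which is prenylated with 5 under CuBr·SMe2 mediation to [3-(methoxymethoxy)-5-methyl-4-(3-methylbut-2-en-1-yl)phenoxy]tri(propan-2-yl)silane F6. TBAF in THF then releases 7.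

Step 12. Under Brønsted acid the freed C6 phenol may add across the protonated prenyl double bond (chroman formation), or the alkene may be hydrated, before the MOM ether is fully cleaved. Fallback, setting out from 25 and returning at 27, so that the free phenol never meets protic acid: selective hydrolysis of the dimethyl acetal only (PPTS, acetone/H2O, rt) gives methyl 6-(2-formyl-4,6-dimethoxyphenoxy)-2-(methoxymethoxy)-4-methyl-3-(3-methylbut-2-en-1-yl)benzoate F7. NaBH4 in MeOH at 0 °C gives methyl 6-[2-(hydroxymethyl)-4,6-dimethoxyphenoxy]-2-(methoxymethoxy)-4-methyl-3-(3-methylbut-2-en-1-yl)benzoate F8. The MOM group is then transferred to a thiol under Lewis-acid conditions (ZnBr2, n-PrSH, CH2Cl2, 0 °C, minutes), which gives 27 directly.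

Further compounds
F1 | step 11 | 2-(dimethoxymethyl)-4,6-dimethoxyphenol | COc1cc(OC)c(O)c(C(OC)OC)c1
F2 | step 11 | 2-[3-(methoxymethoxy)-5-methyl-4-(3-methylbut-2-en-1-yl)phenoxy]-1-(dimethoxymethyl)-3,5-dimethoxybenzene | COCOc1cc(Oc2c(C(OC)OC)cc(OC)cc2OC)cc(C)c1CC=C(C)C
F3 | step 11 | {2-[2-(dimethoxymethyl)-4,6-dimethoxyphenoxy]-6-(methoxymethoxy)-4-methyl-5-(3-methylbut-2-en-1-yl)phenyl}lithium | COCOc1c([Li])c(Oc2c(C(OC)OC)cc(OC)cc2OC)cc(C)c1CC=C(C)C
F4 | step 3 | [4-bromo-3-(methoxymethoxy)-5-methylphenoxy]tri(propan-2-yl)silane | COCOc1cc(O[Si](C(C)C)(C(C)C)C(C)C)cc(C)c1Br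
F5 | step 3 | [2-(methoxymethoxy)-6-methyl-4-(triisopropylsilyloxy)phenyl]lithium | COCOc1cc(O[Si](C(C)C)(C(C)C)C(C)C)cc(C)c1[Li]
F6 | step 3 | [3-(methoxymethoxy)-5-methyl-4-(3-methylbut-2-en-1-yl)phenoxy]tri(propan-2-yl)silane | COCOc1cc(O[Si](C(C)C)(C(C)C)C(C)C)cc(C)c1CC=C(C)C
F7 | step 12 | methyl 6-(2-formyl-4,6-dimethoxyphenoxy)-2-(methoxymethoxy)-4-methyl-3-(3-methylbut-2-en-1-yl)benzoate | COC(=O)c1c(Oc2c(C=O)cc(OC)cc2OC)cc(C)c(CC=C(C)C)c1OCOC
F8 | step 12 | methyl 6-[2-(hydroxymethyl)-4,6-dimethoxyphenoxy]-2-(methoxymethoxy)-4-methyl-3-(3-methylbut-2-en-1-yl)benzoate | COC(=O)c1c(Oc2c(CO)cc(OC)cc2OC)cc(C)c(CC=C(C)C)c1OCOC
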